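**Retrosynthetic overview**
- The target is unmasked last by N-detosylation and global desilylation; one indole ring is bought (indole-3-carbaldehyde), and the 3-(2-hydroxyethyl)indole ring is the only ring built, late, by Larock heteroannulation of 2-iodoaniline with an internal alkyne.
- The alkyne comes from the vinyl group of a homoallylic alcohol: oxidative cleavage, dibromo-olefination, then acetylide opening of oxirane.
- Key C–C bond (bis-indolyl CH to carbinol CH): chiral-phosphoric-acid-catalysed carbonyl allylation of (silyloxy)acetaldehyde with an (E)-γ-(indol-3-yl)allyl pinacol boronate, which sets both stereocentres (anti) in one step.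
- The allyl boronate comes from indole-3-carbaldehyde by N-tosylation, Wittig olefination, DIBAL reduction and Pd-catalysed allylic borylation.

Abbreviations: Ts = 4-methylphenylsulfonyl; TBS = tert-butyldimethylsilyl; Bpin = 4,4,5,5-tetramethyl-1,3,2-dioxaborolan-2-yl.

Assumption: the (S)-antipode of the TRIP phosphoric acid is taken to direct attack to the Si face of the aldehyde (mirror image of the Re-face preference recalled for the (R)-acid, to be confirmed by Mosher analysis on the first run); building blocks that deliver carbon atoms are numbered as starting materials, while reagents that deliver only heteroatoms or protecting groups are given on the reagent line.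

**Step 1**
Reactants: 1 1H-indole-3-carbaldehyde
Product: 2 1-tosyl-1H-indole-3-carbaldehyde
Conditions: TsCl (1.2 equiv), Et3N (2 equiv), DMAP (10 mol %), CH2Cl2, 0 °C to rt
Reagents that add atoms: p-toluenesulfonyl chloride, Cc1ccc(cc1)S(Cl)(=O)=O
Why: N-sulfonylation of the acidic indole N–H (DMAP acyl-transfer catalysis) deactivates the indole towards the oxidants and organometallics used later.

**Step 2**
Reactants: 2 1-tosyl-1H-indole-3-carbaldehyde; 3 ethyl (triphenylphosphoranylidene)acetate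
Product: 4 ethyl (E)-3-(1-tosyl-1H-indol-3-yl)acrylate
Conditions: 3 (1.2 equiv), toluene, 90 °C
Reagents that add atoms: none
Why: Wittig olefination with a stabilised ylide gives the (E)-enoate with high selectivity.

**Step 3**
Reactants: 4 ethyl (E)-3-(1-tosyl-1H-indol-3-yl)acrylate
Product: 6 (E)-3-(1-tosyl-1H-indol-3-yl)prop-2-en-1-ol, via enal 5 (not isolated)
Conditions: i-Bu2AlH (2.5 equiv), CH2Cl2, −78 °C to 0 °C; aq Rochelle salt
Reagents that add atoms: none
Why: 1,2-hydride reduction of the conjugated ester (DIBAL reduction) stops at the allylic alcohol and leaves the alkene geometry and the sulfonamide untouched.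

**Step 4**
Reactants: 6 (E)-3-(1-tosyl-1H-indol-3-yl)prop-2-en-1-ol
Product: 7 (E)-3-[3-(Bpin)prop-1-en-1-yl]-1-tosyl-1H-indole
Conditions: B2pin2 (1.3 equiv), [Pd(MeCN)4](BF4)2 (5 mol %), DMSO/MeOH 1:1, 40 °C
Reagents that add atoms: bis(pinacolato)diboron, CC1(C)OB(OC1(C)C)B1OC(C)(C)C(C)(C)O1
Why: Pd-catalysed allylic borylation through a π-allylpalladium intermediate delivers boron to the unhindered terminus and keeps the conjugated (E)-alkene.

**Step 5**
Reactants: 7 (E)-3-[3-(Bpin)prop-1-en-1-yl]-1-tosyl-1H-indole; 8 2-[(tert-butyldimethylsilyl)oxy]acetaldehyde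
Product: 10 (2S,3R)-1-(TBSO)-3-(1-tosyl-1H-indol-3-yl)pent-4-en-2-ol, via pinacol borate 9 (not isolated)
Conditions: 8 (1.5 equiv), (S)-TRIP [(S)-3,3'-bis(2,4,6-triisopropylphenyl)-1,1'-binaphthalene-2,2'-diyl hydrogen phosphate] (5 mol %), 4 Å MS, toluene, −30 °C, 48 h; then aq NaHCO3
Reagents that add atoms: none
Why: Carbonyl allylation (allylboration) through a closed chair transition state: the (E)-boronate gives the anti relationship, and the chiral Brønsted acid bound to the boronate oxygen admits only Si-face attack on the aldehyde, fixing C2 as S and therefore C3 as R.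

**Step 6**
Reactants: 10 (2S,3R)-1-(TBSO)-3-(1-tosyl-1H-indol-3-yl)pent-4-en-2-ol
Product: 11 3-[(3R,4S)-4,5-bis(TBSO)pent-1-en-3-yl]-1-tosyl-1H-indole
Conditions: TBSOTf (1.3 equiv), 2,6-lutidine (2 equiv), CH2Cl2, −78 °C to 0 °C
Reagents that add atoms: tert-butyldimethylsilyl triflate, CC(C)(C)[Si](C)(C)OS(=O)(=O)C(F)(F)F
Why: Silyl ether formation at the hindered secondary alcohol blocks retro-allylation and lactol formation in the next steps and touches no stereocentre.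

**Step 7**
Reactants: 11 3-[(3R,4S)-4,5-bis(TBSO)pent-1-en-3-yl]-1-tosyl-1H-indole
Product: 13 (2R,3S)-3,4-bis(TBSO)-2-(1-tosyl-1H-indol-3-yl)butanal, via vicinal diol 12 (not isolated)
Conditions: OsO4 (2 mol %), NaIO4 (4 equiv), 2,6-lutidine (2 equiv), 1,4-dioxane/H2O 3:1, rt; crude aldehyde used at once
Reagents that add atoms: osmium tetroxide, O=[Os](=O)(=O)=O (catalytic oxygen donor); sodium periodate, [Na+].[O-]I(=O)(=O)=O (terminal oxidant that restores it)
Why: Lemieux–Johnson oxidative cleavage: the monosubstituted alkene is dihydroxylated much faster than the sulfonyl-deactivated indole 2,3-bond, and the buffered, silica-free handling protects the α-indolyl stereocentre.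

**Step 8**
Reactants: 13 (2R,3S)-3,4-bis(TBSO)-2-(1-tosyl-1H-indol-3-yl)butanal; 14 tetrabromomethane
Product: 15 3-[(3R,4S)-1,1-dibromo-4,5-bis(TBSO)pent-1-en-3-yl]-1-tosyl-1H-indole
Conditions: 14 (2 equiv), PPh3 (4 equiv), 2,6-lutidine (2 equiv), CH2Cl2, 0 °C, 30 min
Reagents that add atoms: none
Why: Ramirez dibromo-olefination (first half of the Corey–Fuchs sequence) is a fast, essentially non-basic Wittig-type reaction, so the α-stereocentre is carried through.

**Step 9**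
Reactants: 15 3-[(3R,4S)-1,1-dibromo-4,5-bis(TBSO)pent-1-en-3-yl]-1-tosyl-1H-indole; 16 oxirane
Product: 18 (5R,6S)-6,7-bis(TBSO)-5-(1-tosyl-1H-indol-3-yl)hept-3-yn-1-ol, via lithium acetylide 17 (not isolated)
Conditions: n-BuLi (2.05 equiv), THF, −78 °C, 1 h; then BF3·OEt2 (1.5 equiv), 16 (3 equiv), −78 °C; H2O
Reagents that add atoms: none
Why: Corey–Fuchs alkyne formation (Br/Li exchange, 1,2-shift, deprotonation) followed by BF3-promoted acetylide opening of the epoxide; exact stoichiometry of n-BuLi avoids lithiation of the indole C2–H.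

**Step 10**
Reactants: 18 (5R,6S)-6,7-bis(TBSO)-5-(1-tosyl-1H-indol-3-yl)hept-3-yn-1-ol
Product: 19 3-[(5R,6S)-1,6,7-tris(TBSO)hept-3-yn-5-yl]-1-tosyl-1H-indole
Conditions: TBSCl (1.3 equiv), imidazole (2.5 equiv), DMF, rt
Reagents that add atoms: tert-butyldimethylsilyl chloride, CC(C)(C)[Si](C)(C)Cl
Why: Silylation of the primary alcohol removes a hydroxyl that could chelate palladium and erode the regiochemistry of the annulation.

**Step 11**
Reactants: 19 3-[(5R,6S)-1,6,7-tris(TBSO)hept-3-yn-5-yl]-1-tosyl-1H-indole; 20 2-iodoaniline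
Product: 21 3-[(1S,2S)-2,3-bis(TBSO)-1-{3-[2-(TBSO)ethyl]-1H-indol-2-yl}propyl]-1-tosyl-1H-indole
Conditions: 20 (1.5 equiv), Pd(OAc)2 (10 mol %), LiCl (1 equiv), Na2CO3 (3 equiv), DMF, 100 °C
Reagents that add atoms: none
Why: Larock indole synthesis: syn-carbopalladation puts the aryl group on the alkyne carbon bearing the small CH2CH2OTBS chain and palladium next to the bulky branched carbon, so C–N bond formation places the branched substituent at C2 and the silyloxyethyl chain at C3.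

**Step 12**
Reactants: 21 3-[(1S,2S)-2,3-bis(TBSO)-1-{3-[2-(TBSO)ethyl]-1H-indol-2-yl}propyl]-1-tosyl-1H-indole
Product: 22 3-[(1S,2S)-2,3-bis(TBSO)-1-{3-[2-(TBSO)ethyl]-1H-indol-2-yl}propyl]-1H-indole
Conditions: Mg turnings (10 equiv), MeOH, sonication, rt
Reagents that add atoms: none
Why: Single-electron reductive cleavage of the sulfonamide N–S bond (Mg/MeOH desulfonylation) is neutral towards silyl ethers and the bis-indolyl methine.

**Step 13**
Reactants: 22 3-[(1S,2S)-2,3-bis(TBSO)-1-{3-[2-(TBSO)ethyl]-1H-indol-2-yl}propyl]-1H-indole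
Product: 23 Colletotryptin B, (2S,3S)-3-[3-(2-hydroxyethyl)-1H-indol-2-yl]-3-(1H-indol-3-yl)propane-1,2-diol
Conditions: Bu4NF (5 equiv), THF, rt
Reagents that add atoms: none
Why: Fluoride-driven Si–O cleavage (global desilylation) releases the triol under non-acidic conditions that the acid-sensitive 2,3'-bis(indolyl)methane tolerates.

**Compound list**
1 | 1H-indole-3-carbaldehyde | O=Cc1c[nH]c2ccccc12 | starting material
2 | 1-tosyl-1H-indole-3-carbaldehyde | O=Cc1cn(S(=O)(=O)c2ccc(C)cc2)c2ccccc12 | intermediate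
3 | ethyl (triphenylphosphoranylidene)acetate | CCOC(=O)C=P(c1ccccc1)(c1ccccc1)c1ccccc1 | starting material
4 | ethyl (E)-3-(1-tosyl-1H-indol-3-yl)acrylate | CCOC(=O)/C=C/c1cn(S(=O)(=O)c2ccc(C)cc2)c2ccccc12 | intermediate
5 | (E)-3-(1-tosyl-1H-indol-3-yl)acrylaldehyde | O=C/C=C/c1cn(S(=O)(=O)c2ccc(C)cc2)c2ccccc12 | intermediate
6 | (E)-3-(1-tosyl-1H-indol-3-yl)prop-2-en-1-ol | OC/C=C/c1cn(S(=O)(=O)c2ccc(C)cc2)c2ccccc12 | intermediate
7 | (E)-3-[3-(Bpin)prop-1-en-1-yl]-1-tosyl-1H-indole | CC1(C)OB(C/C=C/c2cn(S(=O)(=O)c3ccc(C)cc3)c3ccccc23)OC1(C)C | intermediate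
8 | 2-[(tert-butyldimethylsilyl)oxy]acetaldehyde | CC(C)(C)[Si](C)(C)OCC=O | starting material
9 | 2-{[(2S,3R)-1-(TBSO)-3-(1-tosyl-1H-indol-3-yl)pent-4-en-2-yl]oxy}-4,4,5,5-tetramethyl-1,3,2-dioxaborolane | C=C[C@H](c1cn(S(=O)(=O)c2ccc(C)cc2)c2ccccc12)[C@H](OB1OC(C)(C)C(C)(C)O1)CO[Si](C)(C)C(C)(C)C | intermediate
10 | (2S,3R)-1-(TBSO)-3-(1-tosyl-1H-indol-3-yl)pent-4-en-2-ol | C=C[C@H](c1cn(S(=O)(=O)c2ccc(C)cc2)c2ccccc12)[C@H](O)CO[Si](C)(C)C(C)(C)C | intermediate
11 | 3-[(3R,4S)-4,5-bis(TBSO)pent-1-en-3-yl]-1-tosyl-1H-indole | C=C[C@H](c1cn(S(=O)(=O)c2ccc(C)cc2)c2ccccc12)[C@H](O[Si](C)(C)C(C)(C)C)CO[Si](C)(C)C(C)(C)C | intermediate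
12 | (2RS,3S,4S)-4,5-bis(TBSO)-3-(1-tosyl-1H-indol-3-yl)pentane-1,2-diol (both C2 epimers; the two existing stereocentres as in 11) | OCC(O)[C@H](c1cn(S(=O)(=O)c2ccc(C)cc2)c2ccccc12)[C@H](O[Si](C)(C)C(C)(C)C)CO[Si](C)(C)C(C)(C)C | intermediate
13 | (2R,3S)-3,4-bis(TBSO)-2-(1-tosyl-1H-indol-3-yl)butanal | O=C[C@H](c1cn(S(=O)(=O)c2ccc(C)cc2)c2ccccc12)[C@H](O[Si](C)(C)C(C)(C)C)CO[Si](C)(C)C(C)(C)C | intermediate
14 | tetrabromomethane | BrC(Br)(Br)Br | starting material
15 | 3-[(3R,4S)-1,1-dibromo-4,5-bis(TBSO)pent-1-en-3-yl]-1-tosyl-1H-indole | BrC(Br)=C[C@H](c1cn(S(=O)(=O)c2ccc(C)cc2)c2ccccc12)[C@H](O[Si](C)(C)C(C)(C)C)CO[Si](C)(C)C(C)(C)C | intermediate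
16 | oxirane | C1CO1 | starting material
17 | [(3R,4S)-4,5-bis(TBSO)-3-(1-tosyl-1H-indol-3-yl)pent-1-yn-1-yl]lithium | [Li]C#C[C@H](c1cn(S(=O)(=O)c2ccc(C)cc2)c2ccccc12)[C@H](O[Si](C)(C)C(C)(C)C)CO[Si](C)(C)C(C)(C)C | intermediate
18 | (5R,6S)-6,7-bis(TBSO)-5-(1-tosyl-1H-indol-3-yl)hept-3-yn-1-ol | OCCC#C[C@H](c1cn(S(=O)(=O)c2ccc(C)cc2)c2ccccc12)[C@H](O[Si](C)(C)C(C)(C)C)CO[Si](C)(C)C(C)(C)C | intermediate
19 | 3-[(5R,6S)-1,6,7-tris(TBSO)hept-3-yn-5-yl]-1-tosyl-1H-indole | CC(C)(C)[Si](C)(C)OCCC#C[C@H](c1cn(S(=O)(=O)c2ccc(C)cc2)c2ccccc12)[C@H](O[Si](C)(C)C(C)(C)C)CO[Si](C)(C)C(C)(C)C | intermediate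
20 | 2-iodoaniline | Nc1ccccc1I | starting material
21 | 3-[(1S,2S)-2,3-bis(TBSO)-1-{3-[2-(TBSO)ethyl]-1H-indol-2-yl}propyl]-1-tosyl-1H-indole | CC(C)(C)[Si](C)(C)OCCc1c([C@H](c2cn(S(=O)(=O)c3ccc(C)cc3)c3ccccc23)[C@H](O[Si](C)(C)C(C)(C)C)CO[Si](C)(C)C(C)(C)C)[nH]c2ccccc12 | intermediate
22 | 3-[(1S,2S)-2,3-bis(TBSO)-1-{3-[2-(TBSO)ethyl]-1H-indol-2-yl}propyl]-1H-indole | CC(C)(C)[Si](C)(C)OCCc1c([C@H](c2c[nH]c3ccccc23)[C@H](O[Si](C)(C)C(C)(C)C)CO[Si](C)(C)C(C)(C)C)[nH]c2ccccc12 | intermediate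
23 | Colletotryptin B, (2S,3S)-3-[3-(2-hydroxyethyl)-1H-indol-2-yl]-3-(1H-indol-3-yl)propane-1,2-diol | OCCc1c([C@H](c2c[nH]c3ccccc23)[C@H](O)CO)[nH]c2ccccc12 | target

**Totals**
Total step count: 13. Longest linear sequence: 13 steps (1 to 23).

**Three steps most likely to fail**

Step 5 (catalytic asymmetric allylboration). The γ-heteroaryl boronate and the α-silyloxy aldehyde have no exact precedent with this catalyst, so the enantiomeric excess or the rate may be poor. The fallback sets out from 7 and 8 and comes back at 10; it gives up asymmetric catalysis for a racemic synthesis with classical resolution. Heating 7 with 8 in toluene at 50 °C without catalyst still passes through the chair transition state and gives the racemic anti pinacol borate F1, hydrolysed on work-up to the racemic anti alcohol F2. Esterification with (S)-2-methoxy-2-phenylacetic acid (DCC, DMAP, CH2Cl2) gives two diastereomeric esters that are separated on silica: the (S)-methoxyphenylacetate of the (2S,3R)-alcohol F3 and the (S)-methoxyphenylacetate of the (2R,3S)-alcohol F4, told apart by the aryl shielding pattern in the 1H NMR spectrum. Methanolysis of F3 (K2CO3, MeOH, rt) returns enantiopure 10.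

Step 7 (formation and use of the α-indolyl aldehyde 13). The aldehyde may epimerise or lose the β-silyloxy group before it is olefinated. The fallback sets out from 11 and comes back at 21; it avoids any carbonyl group next to the stereocentre and builds the second indole on the alkene instead of on an alkyne. Cross-metathesis of 11 with 2-nitrostyrene (second-generation Hoveyda–Grubbs catalyst, RuCl2(H2IMes)(=CH-C6H4-2-OiPr), toluene, 60 °C) gives the (E)-2-nitrostyryl compound F5. Reductive N-heteroannulation (Pd(OAc)2, 1,10-phenanthroline, CO 4 bar, DMF, 100 °C) closes the ring onto the alkene carbon next to the stereocentre and gives the 2-substituted indole F6. Reductive C3-alkylation of F6 with aldehyde 8 (Et3SiH, CF3CO2H, CH2Cl2, 0 °C) then gives 21 directly.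

Step 11 (Larock heteroannulation). The hindered alkyne may react slowly or give the regioisomeric indole. The fallback sets out from 15 and comes back at 21; it fixes the regiochemistry by joining the aryl ring to a terminal alkyne first. Treatment of 15 with n-BuLi (2.05 equiv, THF, −78 °C) and quenching with water gives the terminal alkyne F7. Sonogashira coupling with N-(2-iodophenyl)-2,2,2-trifluoroacetamide (PdCl2(PPh3)2, CuI, Et3N, THF, rt) gives the o-alkynyl trifluoroacetanilide F8. Cacchi aminopalladation–reductive elimination with ethyl iodoacetate (Pd(PPh3)4, K2CO3, THF, 60 °C) forms the indole with the carbon chain already at C3 and loses the trifluoroacetyl group, giving the ethyl indol-3-ylacetate F9. Reduction with LiBH4 (THF, 0 °C to rt) gives the 2-(indol-3-yl)ethanol F10, and silylation (TBSCl, imidazole, DMF) gives 21.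

**Further compounds**
F1 | step 5 | racemic anti pinacol borate (9 and its mirror image, 1:1) | C=C[C@H](c1cn(S(=O)(=O)c2ccc(C)cc2)c2ccccc12)[C@H](OB1OC(C)(C)C(C)(C)O1)CO[Si](C)(C)C(C)(C)C.C=C[C@@H](c1cn(S(=O)(=O)c2ccc(C)cc2)c2ccccc12)[C@@H](OB1OC(C)(C)C(C)(C)O1)CO[Si](C)(C)C(C)(C)C
F2 | step 5 | racemic anti alcohol (10 and its (2R,3S) enantiomer, 1:1) | C=C[C@H](c1cn(S(=O)(=O)c2ccc(C)cc2)c2ccccc12)[C@H](O)CO[Si](C)(C)C(C)(C)C.C=C[C@@H](c1cn(S(=O)(=O)c2ccc(C)cc2)c2ccccc12)[C@@H](O)CO[Si](C)(C)C(C)(C)C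
F3 | step 5 | (2S,3R)-1-(TBSO)-3-(1-tosyl-1H-indol-3-yl)pent-4-en-2-yl (S)-2-methoxy-2-phenylacetate | C=C[C@H](c1cn(S(=O)(=O)c2ccc(C)cc2)c2ccccc12)[C@H](OC(=O)[C@@H](OC)c1ccccc1)CO[Si](C)(C)C(C)(C)C
F4 | step 5 | (2R,3S)-1-(TBSO)-3-(1-tosyl-1H-indol-3-yl)pent-4-en-2-yl (S)-2-methoxy-2-phenylacetate | C=C[C@@H](c1cn(S(=O)(=O)c2ccc(C)cc2)c2ccccc12)[C@@H](OC(=O)[C@@H](OC)c1ccccc1)CO[Si](C)(C)C(C)(C)C
F5 | step 7 | 3-[(1E,3R,4S)-4,5-bis(TBSO)-1-(2-nitrophenyl)pent-1-en-3-yl]-1-tosyl-1H-indole | [O-][N+](=O)c1ccccc1/C=C/[C@H](c1cn(S(=O)(=O)c2ccc(C)cc2)c2ccccc12)[C@H](O[Si](C)(C)C(C)(C)C)CO[Si](C)(C)C(C)(C)C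
F6 | step 7 | 3-[(1S,2S)-2,3-bis(TBSO)-1-(1H-indol-2-yl)propyl]-1-tosyl-1H-indole | c1ccc2[nH]c(cc2c1)[C@H](c1cn(S(=O)(=O)c3ccc(C)cc3)c3ccccc13)[C@H](O[Si](C)(C)C(C)(C)C)CO[Si](C)(C)C(C)(C)C
F7 | step 11 | 3-[(3R,4S)-4,5-bis(TBSO)pent-1-yn-3-yl]-1-tosyl-1H-indole | C#C[C@H](c1cn(S(=O)(=O)c2ccc(C)cc2)c2ccccc12)[C@H](O[Si](C)(C)C(C)(C)C)CO[Si](C)(C)C(C)(C)C
F8 | step 11 | N-{2-[(3R,4S)-4,5-bis(TBSO)-3-(1-tosyl-1H-indol-3-yl)pent-1-yn-1-yl]phenyl}-2,2,2-trifluoroacetamide | FC(F)(F)C(=O)Nc1ccccc1C#C[C@H](c1cn(S(=O)(=O)c2ccc(C)cc2)c2ccccc12)[C@H](O[Si](C)(C)C(C)(C)C)CO[Si](C)(C)C(C)(C)C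
F9 | step 11 | ethyl 2-{2-[(1S,2S)-2,3-bis(TBSO)-1-(1-tosyl-1H-indol-3-yl)propyl]-1H-indol-3-yl}acetate | CCOC(=O)Cc1c([C@H](c2cn(S(=O)(=O)c3ccc(C)cc3)c3ccccc23)[C@H](O[Si](C)(C)C(C)(C)C)CO[Si](C)(C)C(C)(C)C)[nH]c2ccccc12
F10 | step 11 | 2-{2-[(1S,2S)-2,3-bis(TBSO)-1-(1-tosyl-1H-indol-3-yl)propyl]-1H-indol-3-yl}ethanol | OCCc1c([C@H](c2cn(S(=O)(=O)c3ccc(C)cc3)c3ccccc23)[C@H](O[Si](C)(C)C(C)(C)C)CO[Si](C)(C)C(C)(C)C)[nH]c2ccccc12
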